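The route rests on disconnecting two neighbouring bonds of the benzene ring, C1–C(alkenyl) and C2–O; the key step exploits the ortho relationship of the C1 side chain and the C2 hydroxyl, with C2 next to the C3 methoxy. In one three-component operation 3,5-dimethoxy-4-methylbenzyne is carbometalated at C1 by a chiral alkenylmagnesium and the resulting C2–Mg bond is borylated and oxidised to the phenol, the C3 methoxy fixing the regiochemistry. The aryne precursor is the symmetric 5-chloro-1,3-dimethoxy-2-methylbenzene; the nucleophile comes from (S)-2-bromo-6-methylhepta-1,5-dien-3-ol, which carries the only stereocentre and is used unprotected as its magnesium alkoxide. Selective phenol silylation, angeloylation and desilylation finish the synthesis.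

Key step: step 5

Remark on numbering: ring atoms of the target are C1 (alkenyl chain), C2 (OH), C3 (OMe), C4 (Me), C5 (OMe), C6 (H).

Remark on the precursor design: the carbinol oxygen passes through the key step as a metal alkoxide and not as a silyl ether. An alkoxide cannot migrate to the carbanion formed at C2 (a silyl group could, by a 1,5 oxygen-to-carbon shift). It is also not a leaving group from the position β to the alkenyl–metal bond, so no allene can form. This choice saves one protection and one deprotection step. The aryl chloride is made in one flask from 2,6-dimethoxytoluene.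

Assumption: 2,6-dimethoxytoluene, acrolein, angelic acid, (−)-B-methoxydiisopinocampheylborane [from (+)-α-pinene] and the other reagents named are taken as commercially available.

Step 1
Reactants: 1 2,6-dimethoxytoluene
Product: 3 5-chloro-1,3-dimethoxy-2-methylbenzene, via aryl pinacol boronate 2 (not isolated)
Conditions: [Ir(OMe)(cod)]2 (1.5 mol %), 4,4′-di-tert-butyl-2,2′-bipyridine (3 mol %), B2pin2 (1 equiv), THF, 80 °C; evaporate; CuCl2 (3 equiv), MeOH/H2O 1:1, 80 °C
Reagents that add atoms: copper dichloride, Cl[Cu]Cl (chlorine of 3); bis(pinacolato)diboron, CC1(C)OB(OC1(C)C)B1OC(C)(C)C(C)(C)O1 (boryl group of 2 only)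
Why: Iridium-catalysed C–H borylation is sterically controlled and should take place only at C5, the one ring C–H of 1 with no ortho substituent, and the aryl boronate is then converted into the chloride by copper-mediated chlorodeboronation in the same flask.

Step 2
Reactants: 4 acrolein
Product: 6 2-bromoacrolein, via 2,3-dibromopropanal 5 (not isolated)
Conditions: Br2, CH2Cl2, −78 °C; then Et3N, −78 °C → rt; distil and use at once
Reagents that add atoms: bromine, BrBr
Why: Bromination–dehydrobromination: bromine adds across the alkene and triethylamine removes the acidic α-proton with loss of the β-bromide (E1cB), the standard preparation of this aldehyde.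

Step 3
Reactants: 6 2-bromoacrolein
Product: 8 (S)-2-bromohexa-1,5-dien-3-ol, via diisopinocampheylborinate ester 7 (not isolated)
Conditions: (−)-Ipc2BOMe, allylMgBr, Et2O, −78 °C → rt; then 6, Et2O, −78 °C; 3 M NaOH, 30% H2O2, 0 °C → rt
Reagents that add atoms: allylmagnesium bromide, C=CC[Mg]Br (allyl group of 8, passed on through the allylborane); (−)-B-methoxydiisopinocampheylborane, COB([C@@H]1C[C@@H]2C[C@H]([C@H]1C)C2(C)C)[C@@H]1C[C@@H]2C[C@H]([C@H]1C)C2(C)C (boron and isopinocampheyl groups of 7 only)
Why: Brown asymmetric allylboration through a closed chair (Zimmerman–Traxler) transition state; the isopinocampheyl groups derived from (+)-α-pinene direct the allyl group to the Si face of the aldehyde, which here should give the (S)-carbinol because the bromovinyl group outranks the allyl CH2.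

Step 4
Reactants: 8 (S)-2-bromohexa-1,5-dien-3-ol
Product: 9 (S)-2-bromo-6-methylhepta-1,5-dien-3-ol
Conditions: 2-methylbut-2-ene (co-solvent), second-generation Grubbs catalyst RuCl2(=CHPh)(PCy3)(H2IMes) (3 mol %), CH2Cl2, 40 °C
Reagents that add atoms: 2-methylbut-2-ene, CC=C(C)C
Why: Olefin cross-metathesis exchanges the terminal =CH2 of the monosubstituted alkene for =CMe2; the 1,1-disubstituted bromoalkene is too hindered and electron-poor to enter the cycle, and the stereocentre is not touched.

Step 5
Reactants: 9 (S)-2-bromo-6-methylhepta-1,5-dien-3-ol; 3 5-chloro-1,3-dimethoxy-2-methylbenzene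
Product: 16 (S)-6-(3-hydroxy-6-methylhepta-1,5-dien-2-yl)-2,4-dimethoxy-3-methylphenol, via dilithio alkoxide 10 (not isolated), via alkenylmagnesium alkoxide 11 (not isolated), via aryllithium 12 (not isolated), via aryne 13 (not isolated), via arylmagnesium adduct 14 (not isolated), via cyclic methyl boronate 15 (not isolated)
Conditions: 9 (1.5 equiv), t-BuLi (3 equiv per 9), Et2O, −78 °C, then MgBr2·OEt2 (2 equiv per 9), −78 → 0 °C; separately 3 (1.0 equiv), s-BuLi (1.0 equiv), THF, −78 °C; add the solution of 11, −78 °C → rt; B(OMe)3, −78 → 0 °C; 3 M NaOH, 30% H2O2, 0 °C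
Reagents that add atoms: hydrogen peroxide, OO (phenolic oxygen of 16); tert-butyllithium, CC(C)(C)[Li] (lithium of 10 only); magnesium dibromide etherate, Br[Mg]Br (magnesium bromide of 11 and 14 only); sec-butyllithium, CCC(C)[Li] (lithium of 12 only); trimethyl borate, COB(OC)OC (boron and B–OMe of 15 only)
Why: Tert-butyllithium deprotonates the hydroxyl and exchanges the bromine of 9, MgBr2 turns dilithio species 10 into alkenylmagnesium alkoxide 11, and ortho-lithiation of 3 between Cl and OMe gives 12, which loses LiCl on warming to aryne 13; the C–Mg bond of 11 adds across the strained triple bond to give arylmagnesium 14, B(OMe)3 captures it as boronate 15, and alkaline peroxide turns C2–B into C2–O by 1,2-shift of the aryl group from boron to oxygen. The closest known reaction type is the carbomagnesiation of arynes by Grignard reagents with electrophilic trapping of the new aryl Grignard reagent (three-component aryne coupling), joined to the standard borate oxidation of an arylmagnesium to a phenol. No ring is closed and no stereocentre is formed; the carbinol centre of 9 is a spectator because its C–H is not acidic and its C–O bond is never broken. The step needs regioselective addition to the unsymmetrical aryne: the C3 methoxy beside the triple bond makes the remote terminus C1 the more electrophilic and less hindered carbon and stabilises the developing carbanion at C2 inductively and by coordination to magnesium, so carbon should go to C1 and metal to C2. Because 3 is symmetric only one aryne can form, and an excess of 11 over the hindered aryllithium 12 should suppress addition of 12 to the aryne. Alkaline hydrogen peroxide at 0 °C oxidises the C–B bond and should leave the three alkenes alone.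

Step 6
Reactants: 16 (S)-6-(3-hydroxy-6-methylhepta-1,5-dien-2-yl)-2,4-dimethoxy-3-methylphenol
Product: 17 (S)-2-[2-(tert-butyldimethylsilyloxy)-3,5-dimethoxy-4-methylphenyl]-6-methylhepta-1,5-dien-3-ol
Conditions: TBSCl (1.05 equiv), imidazole, DMF, 0 °C
Reagents that add atoms: tert-butyldimethylsilyl chloride, CC(C)(C)[Si](C)(C)Cl
Why: Chemoselective O-silylation: the acidic phenol is engaged by imidazole as a phenoxide ion pair and should react faster than the secondary allylic carbinol, which is hindered by the neighbouring fully substituted alkene carbon, so one equivalent of silyl chloride at 0 °C should stop at the aryl silyl ether.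

Step 7
Reactants: 17 (S)-2-[2-(tert-butyldimethylsilyloxy)-3,5-dimethoxy-4-methylphenyl]-6-methylhepta-1,5-dien-3-ol; 18 angelic acid
Product: 20 (S)-2-[2-(tert-butyldimethylsilyloxy)-3,5-dimethoxy-4-methylphenyl]-6-methylhepta-1,5-dien-3-yl (Z)-2-methylbut-2-enoate, via mixed anhydride 19 (not isolated)
Conditions: 18, 2,4,6-trichlorobenzoyl chloride, Et3N, toluene, rt; then 17, toluene, 80 °C (no DMAP)
Reagents that add atoms: 2,4,6-trichlorobenzoyl chloride, O=C(Cl)c1c(Cl)cc(Cl)cc1Cl (atoms stay in intermediate 19 only)
Why: Yamaguchi-type mixed-anhydride esterification: the alcohol attacks the angeloyl carbonyl of 19 because the other carbonyl is shielded by two ortho chlorines, and leaving out DMAP avoids the conjugate addition–elimination that turns angelates into tiglates; the acyl–oxygen bond is formed with retention at the stereocentre.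

Step 8
Reactants: 20 (S)-2-[2-(tert-butyldimethylsilyloxy)-3,5-dimethoxy-4-methylphenyl]-6-methylhepta-1,5-dien-3-yl (Z)-2-methylbut-2-enoate
Product: 21 (S)-2-(2-hydroxy-3,5-dimethoxy-4-methylphenyl)-6-methylhepta-1,5-dien-3-yl (Z)-2-methylbut-2-enoate
Conditions: TBAF, AcOH, THF, 0 °C
Reagents that add atoms: none
Why: Fluoride-mediated desilylation: aryl silyl ethers are cleaved fast because phenoxide leaves silicon easily, and the acetic acid buffer protonates the phenoxide at once, so acyl transfer from the neighbouring ester and isomerisation of the angelate should not occur.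

Compound list
1 | 2,6-dimethoxytoluene (1,3-dimethoxy-2-methylbenzene) | COc1cccc(OC)c1C | starting material
2 | 2-(3,5-dimethoxy-4-methylphenyl)-4,4,5,5-tetramethyl-1,3,2-dioxaborolane | COc1cc(B2OC(C)(C)C(C)(C)O2)cc(OC)c1C | intermediate (not isolated)
3 | 5-chloro-1,3-dimethoxy-2-methylbenzene | COc1cc(Cl)cc(OC)c1C | intermediate
4 | acrolein (prop-2-enal) | C=CC=O | starting material
5 | 2,3-dibromopropanal (racemic) | O=CC(Br)CBr | intermediate (not isolated)
6 | 2-bromoacrolein (2-bromoprop-2-enal) | C=C(Br)C=O | intermediate
7 | (S)-2-bromohexa-1,5-dien-3-yl bis[(1R,2S,3R,5R)-2,6,6-trimethylbicyclo[3.1.1]heptan-3-yl]borinate | C=C(Br)[C@H](CC=C)OB([C@@H]1C[C@@H]2C[C@H]([C@H]1C)C2(C)C)[C@@H]1C[C@@H]2C[C@H]([C@H]1C)C2(C)C | intermediate (not isolated)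
8 | (S)-2-bromohexa-1,5-dien-3-ol | C=C(Br)[C@H](CC=C)O | intermediate
9 | (S)-2-bromo-6-methylhepta-1,5-dien-3-ol | C=C(Br)[C@H](CC=C(C)C)O | intermediate
10 | lithium (S)-2-lithio-6-methylhepta-1,5-dien-3-olate | C=C([Li])[C@H](CC=C(C)C)O[Li] | intermediate (not isolated)
11 | bromomagnesium (S)-2-(bromomagnesio)-6-methylhepta-1,5-dien-3-olate | C=C([Mg]Br)[C@H](CC=C(C)C)O[Mg]Br | intermediate (not isolated)
12 | (6-chloro-2,4-dimethoxy-3-methylphenyl)lithium | COc1cc(Cl)c([Li])c(OC)c1C | intermediate (not isolated)
13 | 3,5-dimethoxy-4-methylbenzyne | COC1=C(C)C(OC)=CC#C1 | intermediate (not isolated)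
14 | bromomagnesium (S)-2-[2-(bromomagnesio)-3,5-dimethoxy-4-methylphenyl]-6-methylhepta-1,5-dien-3-olate | C=C(c1cc(OC)c(C)c(OC)c1[Mg]Br)[C@H](CC=C(C)C)O[Mg]Br | intermediate (not isolated)
15 | (S)-1,6,8-trimethoxy-7-methyl-4-methylidene-3-(3-methylbut-2-enyl)-3,4-dihydro-1H-2,1-benzoxaborinine (cyclic methyl boronate) | C=C1c2cc(OC)c(C)c(OC)c2B(OC)O[C@H]1CC=C(C)C | intermediate (not isolated)
16 | (S)-6-(3-hydroxy-6-methylhepta-1,5-dien-2-yl)-2,4-dimethoxy-3-methylphenol | C=C(c1cc(OC)c(C)c(OC)c1O)[C@H](CC=C(C)C)O | intermediate
17 | (S)-2-[2-(tert-butyldimethylsilyloxy)-3,5-dimethoxy-4-methylphenyl]-6-methylhepta-1,5-dien-3-ol | C=C(c1cc(OC)c(C)c(OC)c1O[Si](C)(C)C(C)(C)C)[C@H](CC=C(C)C)O | intermediate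
18 | angelic acid, (Z)-2-methylbut-2-enoic acid | C/C=C(/C)C(=O)O | starting material
19 | (Z)-2-methylbut-2-enoic 2,4,6-trichlorobenzoic anhydride | C/C=C(/C)C(=O)OC(=O)c1c(Cl)cc(Cl)cc1Cl | intermediate (not isolated)
20 | (S)-2-[2-(tert-butyldimethylsilyloxy)-3,5-dimethoxy-4-methylphenyl]-6-methylhepta-1,5-dien-3-yl (Z)-2-methylbut-2-enoate | C=C(c1cc(OC)c(C)c(OC)c1O[Si](C)(C)C(C)(C)C)[C@H](CC=C(C)C)OC(=O)/C(C)=C\C | intermediate
21 | (S)-2-(2-hydroxy-3,5-dimethoxy-4-methylphenyl)-6-methylhepta-1,5-dien-3-yl (Z)-2-methylbut-2-enoate | C=C(c1cc(OC)c(C)c(OC)c1O)[C@H](CC=C(C)C)OC(=O)/C(C)=C\C | target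

Total step count: 8 steps.
Longest linear sequence: 7 steps (acrolein 4 through steps 2, 3, 4, 5, 6, 7 and 8 to 21); the aryl chloride branch adds step 1.

Steps most likely to fail

Step 5. The short-lived aryne may be consumed by addition of the lithiated chloride to it before the alkenylmagnesium captures it, or the hindered C2–Mg bond may be protonated before it is borylated. The fallback makes the two bonds one after the other by known chemistry. It sets out from 3 and 9. Compound 3 is lithiated as in step 5 (s-BuLi, THF, −78 °C), but 12 is trapped at −78 °C with B(OMe)3 before LiCl is lost and then oxidised (NaOH, H2O2) to 6-chloro-2,4-dimethoxy-3-methylphenol F1. Silylation (TBSCl, imidazole, DMF) gives tert-butyl(6-chloro-2,4-dimethoxy-3-methylphenoxy)dimethylsilane F2. Separately 9 is converted through 10 (t-BuLi, 3 equiv, Et2O, −78 °C) and ZnBr2 (2 equiv) into bromozinc (S)-2-(bromozincio)-6-methylhepta-1,5-dien-3-olate F3. Negishi coupling of F2 with F3 (Pd2(dba)3, RuPhos, THF, 70 °C; zerovalent palladium inserts into the C–Cl bond) should give 17 after aqueous work-up, where the route is rejoined before step 7.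

Step 7. The activated angeloyl group may isomerise to the tigloyl isomer, or acylation of the hindered carbinol may be too slow. The fallback builds the Z-alkene after the acylation. It sets out from 17, which is esterified with 2-[bis(2,2,2-trifluoroethoxy)phosphoryl]propanoic acid (DCC, DMAP, CH2Cl2) to (S)-2-[2-(tert-butyldimethylsilyloxy)-3,5-dimethoxy-4-methylphenyl]-6-methylhepta-1,5-dien-3-yl 2-[bis(2,2,2-trifluoroethoxy)phosphoryl]propanoate F4 (both epimers at the phosphorus-bearing carbon). Still–Gennari olefination of F4 with acetaldehyde (KN(SiMe3)2, 18-crown-6, THF, −78 °C) should form the (Z)-2-methylbut-2-enoate under kinetic control and give 20, where the route is rejoined before step 8.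

Step 3. The sensitive aldehyde may polymerise, or facial selectivity in the allyl transfer may be insufficient. The fallback sets the stereocentre by reduction instead of C–C bond formation. It sets out from 6, which is allylated without stereocontrol under Barbier conditions (allyl bromide, zinc dust, THF/aqueous NH4Cl) to racemic 2-bromohexa-1,5-dien-3-ol F5. Oxidation with Dess–Martin periodinane (NaHCO3, CH2Cl2, 0 °C) gives 2-bromohexa-1,5-dien-3-one F6, which is kept cold to avoid shift of the β,γ-alkene into conjugation. Corey–Bakshi–Shibata reduction with (R)-2-methyl-CBS-oxazaborolidine and catecholborane (toluene, −78 °C), in which the bromovinyl group acts as the large substituent, should give (S)-carbinol 8, where the route is rejoined before step 4.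

Further compounds
F1 | step 5 | 6-chloro-2,4-dimethoxy-3-methylphenol | COc1cc(Cl)c(O)c(OC)c1C
F2 | step 5 | tert-butyl(6-chloro-2,4-dimethoxy-3-methylphenoxy)dimethylsilane | COc1cc(Cl)c(O[Si](C)(C)C(C)(C)C)c(OC)c1C
F3 | step 5 | bromozinc (S)-2-(bromozincio)-6-methylhepta-1,5-dien-3-olate | C=C([Zn]Br)[C@H](CC=C(C)C)O[Zn]Br
F4 | step 7 | (S)-2-[2-(tert-butyldimethylsilyloxy)-3,5-dimethoxy-4-methylphenyl]-6-methylhepta-1,5-dien-3-yl 2-[bis(2,2,2-trifluoroethoxy)phosphoryl]propanoate | C=C(c1cc(OC)c(C)c(OC)c1O[Si](C)(C)C(C)(C)C)[C@H](CC=C(C)C)OC(=O)C(C)P(=O)(OCC(F)(F)F)OCC(F)(F)F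
F5 | step 3 | racemic 2-bromohexa-1,5-dien-3-ol | C=C(Br)C(O)CC=C
F6 | step 3 | 2-bromohexa-1,5-dien-3-one | C=C(Br)C(=O)CC=C
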